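The runs are calculated with constants of no real substance, noise included.

No mass balance closes on target and starting material alone in the gamma flask: at 12.0 h they sum to 45.8% of the charge.

in all of them: starting material 0.80 M

| flask | reagent | second substrate | temperature | remark | time |
|---|---|---|---|---|---|
| gamma | 1.6 M | 0.80 M | −20 °C | the very flask that is asked about, followed so far |  |
| epsilon | 1.6 M | 0.80 M | −14 °C | run made earlier |  |
| flask | 1.60 M | 0.800 M | −20 °C |  | 12 h |
- gamma (time / h: target / %, starting material / %): 1.00: 35.4, 57.9; 2.00: 41.8, 45.6; 5.00: 34.3, 33.2; 12.0: 19.6, 26.2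
- epsilon (time / h: target / %, starting material / %): 1.00: 36.8, 51.0; 2.00: 32.2, 43.9; 5.00: 20.4, 35.0; 12.0: 9.4, 25.2

(scatter of a reading: 0.5 percentage points)
- what is taken out of target is counted as made
- the numbers in the tables scatter with a standard deviation of 0.5 percentage points
- target, in percent of the starting material first charged, at 12 h
- what to do for the largest gain in target; "none" if nothing gains more than 2 percentage points (west / north / south / none)
- target present, with what was taken out counted in, in percent of the starting material first charged, after west
- target present, with what was taken out counted in, in percent of the starting material first charged, after south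
- west: at 12 h take out 90% of the target then present, then wait 6.0 h
- north: at 12 h raise the temperature by 10 K, then wait 6.0 h
- south: change nothing and wait 6.0 h more

Call the pool W, target P plus starting material A, as fractions of the charge, and read the gap as over-reaction product from reagent + target. Each pool unit lost cost 2 reagent and each target unit 1, and reagent was charged at 2.00 equivalents, so, reckoning the second substrate as taking no reagent, free reagent is 2W − P. Assume the target share φ = P/W steady, with k the second-order constant:

dW/dt = −kP(2W − P) = −kφ(2 − φ)W²
1/W = 1/W(start) + s·t, with s = kφ(2 − φ)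

Take the drain slope, the hourly rise of 1/W, from 5.00 h to 12.0 h: s = 0.100 h⁻¹. With φ = 0.428, k = 0.149 h⁻¹. Split any pool by the pre-equilibrium quotient Q = P/(A(2W − P)), which reads 1.04 at 12.0 h.

My reckoning:

South: W falls to 35.9%, and Q leaves target 13.5%.
West: bank 17.6%, leaving pool 28.2% and reagent 72.0% of the starting-material charge. Regrowth to Q gives target 11.1%. The drain takes the pool to 23.0%, and at constant share the total is 26.7%.
North: the epsilon run at −14 °C has slope 0.155 h⁻¹, steeper than s.

Charge nothing new: take out the target.

The forecast gives 19.6% now, west as best, 27% after west and 14.5% after south, higher than mine after west and after south, and says of north: “warming speeds the drain and lowers the equilibrium, so it loses target”.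

The flask gives 19.2% and west, gaining 6.6 points, against −5.5 points for south and −13 points for north; west ends at 25.8%, south at 13.7%.

    starting material + reagent ⇌ target (K = 1.50 L mol⁻¹, k = 0.00786 L mol⁻¹ min⁻¹, Ea = 65.0 kJ mol⁻¹, ΔH = −47.0 kJ mol⁻¹)
    second substrate + reagent ⇌ second product (K = 0.0430 L mol⁻¹, k = 3.16 × 10⁻⁴ L mol⁻¹ min⁻¹, Ea = 66.0 kJ mol⁻¹, ΔH = −51.0 kJ mol⁻¹)
    reagent + target → over-reaction product (k = 0.00313 L mol⁻¹ min⁻¹, Ea = 56.0 kJ mol⁻¹)
    (constants at −20 °C)

Carry s to the neighbour flask read at 50 h: from 45.8% it reckons a pool of 16.7%. That flask holds target 5.06% and starting material 14.2%, a pool of 19.2%, more than reckoned. Its slope since 12 h is 0.0796 h⁻¹, and its target share has fallen to 0.264.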